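The numbers come from no measurement; what happens was integrated by code.

I began at late times, when a molecule of partner has left by one of two exits, and I kept my books on partner.

    substrate + partner + catalyst → product + catalyst, rate k1*[substrate]*[partner]*[catalyst]/(1 + ([substrate]/sat1)) (sat1 = 0.264 M, k1 = 46.9 M⁻² h⁻¹, Ea1 = 47.0 kJ mol⁻¹)
    partner → decomposed reagent (k2 = 2.65 h⁻¹, Ea2 = 112 kJ mol⁻¹)
    (constants at 60 °C)

| setting | Friday's | Sunday's | Wednesday's |
|---|---|---|---|
| substrate | 0.87 M | 0.87 M | 0.87 M |
| partner | 0.913 M | 0.913 M | 0.913 M |
| catalyst | 7.8 mM | 7.8 mM | 7.8 mM |
| temperature | 30 °C | 45 °C | 60 °C |
| time | 12 h | 12 h | 12 h |

- which flask leads in amount of product, in percent of the substrate charged ("all alike" within 1.5 percentage points) (Friday's / Sunday's / Wednesday's / all alike)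
- how much product is there at the end, in percent of the substrate charged: Friday's
- how much product is there at the end, in percent of the substrate charged: Sunday's
- how much product is there at the end, in percent of the substrate charged: Wednesday's

- all constants are for 60 °C and move with temperature by the activation energies

I followed one molecule of partner, the limiting reagent here, though it was charged at 1.05 equivalents. It could decompose, or it could couple with substrate on the catalyst and leave as product. With [substrate] held at its charge, both exits were first-order for the molecule, the coupling being pseudo-first-order. In Wednesday's flask, at the temperature of the constants, I reckoned coupling at 0.0741 h⁻¹ against 2.65 h⁻¹ for decomposition. In Friday's flask these fell by factors of 5.4 and 55, to 0.0138 h⁻¹ and 0.0485 h⁻¹. The chance of ending as product was the coupling rate over the sum of both, 22.2% in Friday's flask; I call this the fork share.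

Friday's ledger opened with 0.913 M of partner. The two exits together gave a time constant of 16.1 h, longer than the 12 h allowed, so by the end I had 52.6% of the partner spent and 0.432 M still on the books. The spent part split into 0.107 M of product and 0.374 M of decomposed reagent, and the three entries closed on the charge. That product entry was 12.3% of the substrate charged. Friday's remaining partner, taking the same fork, would bring product to 23.3%.

Wednesday's time constant was 0.367 h, far shorter than 12 h, so its books closed early. Its fork share of 2.72% gave 2.85% of product. I therefore put Friday's ahead of Wednesday's and made no figure for Sunday's.

The forecast named Friday's, with 12.1% for Friday's, 8% for Sunday's and 2.85% for Wednesday's, on the ground that “heating destroys the reagent far faster than it speeds coupling”.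

The simulation gave 12.1% in Friday's flask, 8.06% in Sunday's and 2.85% in Wednesday's, so Friday's led.

Friday's flask had not come to rest: 47.5% of its partner still stood at 12.0 h. By 120 h that partner was down to 0.0621% and product had reached 22.7%, against the 23.3% that the fork share of 22.2%, reckoned with [substrate] held at its charge, gives for the full charge. Sunday's flask held 0.60% of its partner at the end, and ten times the time left its product at 8.10%. Wednesday's flask was at rest, its partner counted as run out by 1.44 h and standing at 0% at the end, and at 120 h its product still stood at 2.85%.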